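**Retrosynthetic overview**

1. The C4–C8 interflavan bond is cut to an 8-lithiated, benzyl-protected (−)-epiafzelechin (lower unit) and a (2S)-flavanone (upper unit); addition followed by ionic hydrogenation sets the 2,4-cis C4 centre.
2. In the lower unit the C3 carbinol is taken back to a flavan-3-one, whose acidic C2–H lets one dynamic reduction set C2 and C3 together (2R,3R, cis).
3. Ring C of the lower unit is then cut at O1–C8a and C2–C3 at once: 4-(benzyloxy)benzaldehyde supplies O1=C2, and C3 is a silyl-dithiane acyl anion carried through C4 on a fluoroarene (C8a–F).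
4. Enabling feature: in ring C (O1–C2–C3–C4–C4a–C8a) C2 and C3 are two adjacent oxygenated, carbonyl-derived carbons, and C8a lies on the phloroglucinol ring A meta to both C5–O and C7–O, so a fluorine at C8a can be displaced by the C2 alkoxide.
5. Ring order: ring A is bought, lower ring C is closed in step 6, the upper ring C is bought as a chromone, and the two units are joined last.

Key step: step 6

Remark: the ligand enantiomers named in steps 8 and 12 follow the usual stereochemical models of these catalysts; if the sense of induction proved opposite, the mirror-image ligand would be used with nothing else changed.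

**Route**

Step 1
Reactants: 1 1,3,5-trifluorobenzene
Product: 2 1,3-bis(benzyloxy)-5-fluorobenzene
Conditions: BnOH (2.05 equiv), NaH, NMP, 0 °C then 80 °C
Reagents that add atoms: benzyl alcohol, OCc1ccccc1
Why: Twofold SNAr of sodium benzyloxide on the trifluoroarene should stop at the bis-ether, because each alkoxy group introduced slows the next displacement, so that the third fluorine is kept as the later leaving group at C8a.

Step 2
Reactants: 2 1,3-bis(benzyloxy)-5-fluorobenzene
Product: 4 2,4-bis(benzyloxy)-6-fluorobenzaldehyde, via iminium chloride 3 (not isolated)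
Conditions: POCl3, DMF, 0 °C then 70 °C; H2O
Reagents that add atoms: N,N-dimethylformamide, CN(C)C=O; water, O
Why: Vilsmeier–Haack formylation should go para to one benzyloxy group and ortho to the other at the less hindered fluorine-flanked position, which places the future C4 between C8a–F and C5–O.

Step 3
Reactants: 4 2,4-bis(benzyloxy)-6-fluorobenzaldehyde
Product: 5 [2,4-bis(benzyloxy)-6-fluorophenyl]methanol
Conditions: NaBH4, MeOH/THF, 0 °C
Reagents that add atoms: none
Why: Borohydride reduction of the aryl aldehyde; nothing else in 4 is reducible under these conditions.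

Step 4
Reactants: 5 [2,4-bis(benzyloxy)-6-fluorophenyl]methanol
Product: 6 1,5-bis(benzyloxy)-2-(bromomethyl)-3-fluorobenzene
Conditions: PPh3, CBr4, CH2Cl2, 0 °C; used at once
Reagents that add atoms: tetrabromomethane, BrC(Br)(Br)Br
Why: Appel bromination works under neutral conditions, which avoids the acid-triggered self-alkylation of this electron-rich benzylic system.

Step 5
Reactants: 6 1,5-bis(benzyloxy)-2-(bromomethyl)-3-fluorobenzene; 7 2-(trimethylsilyl)-1,3-dithiane
Product: 9 2-{[2,4-bis(benzyloxy)-6-fluorophenyl]methyl}-2-(trimethylsilyl)-1,3-dithiane, via lithiated silyl dithiane 8 (not isolated)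
Conditions: 7, nBuLi, THF, −30 °C; then 6, −78 °C to 0 °C
Reagents that add atoms: none
Why: Corey–Seebach alkylation: the silyl-stabilised lithiodithiane 8 attacks the benzylic bromide by SN2 far faster than it could metalate the fluoroarene, and installs C3 as a silicon-masked acyl anion.

Step 6
Reactants: 9 2-{[2,4-bis(benzyloxy)-6-fluorophenyl]methyl}-2-(trimethylsilyl)-1,3-dithiane; 10 4-(benzyloxy)benzaldehyde
Product: 12 rac-5,7-bis(benzyloxy)-2-[4-(benzyloxy)phenyl]spiro[chromane-3,2'-[1,3]dithiane], via caesium alkoxide 11 (not isolated)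
Conditions: CsF (1.5 equiv), 4 Å MS, DMF, 25 °C then 90 °C
Reagents that add atoms: none
Why: Fluoride attacks the silicon of 9 and frees the dithiane-stabilised carbanion at C3, an acyl anion equivalent (polarity reversal of a carbonyl carbon), which adds to the carbonyl carbon C2 of the non-enolisable aldehyde 10 and so joins two carbons of like polarity; this is the fluoride-promoted variant of the Corey–Seebach addition known for 2-silyl-1,3-dithianes. The caesium alkoxide 11 then attacks C8a and expels fluoride in an intramolecular SNAr through a Meisenheimer adduct, the reaction type by which alkoxides close chromans onto fluoroarenes; the two benzyloxy groups meta to C8a stabilise the adduct inductively and the fully substituted dithiane carbon presses the chain into the cyclising conformation. Ring C of the lower unit is the only ring closed, as a six-membered ring by 6-exo attack of O1 on the arene carbon. C2 is the only new stereocentre and is formed without control on purpose, since C3 is unmasked as a ketone in step 7 and C2 and C3 are then set together in step 8. The selectivity needed is addition of the carbanion to the aldehyde before protonation, secured by the dry medium and the absence of acidic C–H in 10, and O-arylation at one site only, secured by the single fluorine and the six-membered transition state. The fluoride expelled from C8a triggers the next desilylation, so that the only coproduct is Me3SiF.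

Step 7
Reactants: 12 rac-5,7-bis(benzyloxy)-2-[4-(benzyloxy)phenyl]spiro[chromane-3,2'-[1,3]dithiane]
Product: 13 rac-5,7-bis(benzyloxy)-2-[4-(benzyloxy)phenyl]chroman-3-one
Conditions: MeI, CaCO3, MeCN/H2O, 45 °C
Reagents that add atoms: water, O
Why: S-Methylation and hydrolysis of the dithioketal (Corey–Seebach unmasking) under carbonate buffer should free the C3 ketone without touching the benzyl ethers or the electron-rich rings; the racemic state of C2 is of no concern.

Step 8
Reactants: 13 rac-5,7-bis(benzyloxy)-2-[4-(benzyloxy)phenyl]chroman-3-one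
Product: 14 (2R,3R)-5,7-bis(benzyloxy)-2-[4-(benzyloxy)phenyl]chroman-3-ol
Conditions: RuCl(p-cymene)[(R,R)-TsDPEN] (2 mol%), HCO2H (3 equiv), Et3N (6 equiv), EtOAc, 40 °C, argon
Reagents that add atoms: none
Why: Noyori–Ikariya asymmetric transfer hydrogenation under dynamic kinetic resolution: the C2–H, α to the ketone and flanked by aryl and aryloxy, lets the enantiomers of 13 interconvert through the enol under the amine, while the catalyst reduces the 2R ketone by hydride delivery to the C3 face anti to the C2 aryl group, which should give the 2,3-cis (2R,3R) alcohol.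

Step 9
Reactants: 14 (2R,3R)-5,7-bis(benzyloxy)-2-[4-(benzyloxy)phenyl]chroman-3-ol
Product: 15 (2R,3R)-3,5,7-tris(benzyloxy)-2-[4-(benzyloxy)phenyl]chromane
Conditions: NaH, BnBr, Bu4NI (cat.), DMF, 0 °C to rt
Reagents that add atoms: benzyl bromide, BrCc1ccccc1
Why: Williamson etherification caps the C3 hydroxyl against the organolithium chemistry of step 13 with a group that leaves in the final hydrogenolysis; no stereocentre is touched.

Step 10
Reactants: 15 (2R,3R)-3,5,7-tris(benzyloxy)-2-[4-(benzyloxy)phenyl]chromane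
Product: 16 (2R,3R)-3,5,7-tris(benzyloxy)-2-[4-(benzyloxy)phenyl]-8-bromochromane
Conditions: NBS (1.0 equiv), CH2Cl2, −78 °C to −20 °C
Reagents that add atoms: N-bromosuccinimide, O=C1CCC(=O)N1Br
Why: Electrophilic aromatic bromination should go to C8 of ring A, the more accessible of its two doubly activated positions (C6 lies between two benzyloxy groups), as is general for 5,7-bis(benzyloxy)flavans.

Step 11
Reactants: 17 7-hydroxy-4H-chromen-4-one
Product: 18 7-(benzyloxy)-4H-chromen-4-one
Conditions: BnBr, K2CO3, DMF, 50 °C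
Reagents that add atoms: benzyl bromide, BrCc1ccccc1
Why: Williamson etherification of the phenol under carbonate, which leaves the chromone ring intact.

Step 12
Reactants: 18 7-(benzyloxy)-4H-chromen-4-one; 19 [4-(benzyloxy)phenyl]boronic acid
Product: 20 (2S)-7-(benzyloxy)-2-[4-(benzyloxy)phenyl]chroman-4-one
Conditions: Pd(OCOCF3)2 (5 mol%), (R)-t-BuPyOx (6 mol%), NH4PF6, H2O, ClCH2CH2Cl, 60 °C
Reagents that add atoms: none
Why: Palladium-catalysed asymmetric conjugate addition of the arylboronic acid to the chromone (aryl–palladium insertion across C2=C3, then protonolysis of the palladium enolate) sets C2 through the chiral pyridine–oxazoline ligand, and the base-free medium avoids ring-opening racemisation of the flavanone.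

Step 13
Reactants: 16 (2R,3R)-3,5,7-tris(benzyloxy)-2-[4-(benzyloxy)phenyl]-8-bromochromane; 20 (2S)-7-(benzyloxy)-2-[4-(benzyloxy)phenyl]chroman-4-one
Product: 22 (2S)-7-(benzyloxy)-2-[4-(benzyloxy)phenyl]-4-[(2R,3R)-3,5,7-tris(benzyloxy)-2-[4-(benzyloxy)phenyl]chroman-8-yl]chroman-4-ol (both C4 epimers), via 8-aryllithium 21 (not isolated)
Conditions: 16, tBuLi (2.1 equiv), THF, −78 °C; then 20, −78 °C to −40 °C; H2O
Reagents that add atoms: none
Why: Bromine–lithium exchange gives an 8-aryllithium that carries no ortho leaving group and adds to the C4 carbonyl of 20 at low temperature (1,2-addition); the carbinol configuration is irrelevant because the centre is ionised in step 14.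

Step 14
Reactants: 22 (2S)-7-(benzyloxy)-2-[4-(benzyloxy)phenyl]-4-[(2R,3R)-3,5,7-tris(benzyloxy)-2-[4-(benzyloxy)phenyl]chroman-8-yl]chroman-4-ol
Product: 24 (2R,3R)-3,5,7-tris(benzyloxy)-2-[4-(benzyloxy)phenyl]-8-{(2S,4S)-7-(benzyloxy)-2-[4-(benzyloxy)phenyl]chroman-4-yl}chromane, via C4 benzylic cation 23 (not isolated)
Conditions: Et3SiH, CF3CO2H, CH2Cl2, −78 °C to −30 °C
Reagents that add atoms: none
Why: Ionic hydrogenation: acid ionises the tertiary diarylcarbinol to a cation stabilised by the C7 oxygen and O1 of the upper ring A, and Et3SiH delivers hydride axially to the half-chair cation cis to the axial C2–H, which leaves both aryl groups equatorial and should give the 2,4-cis (2S,4S) centre.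

Step 15
Reactants: 24 (2R,3R)-3,5,7-tris(benzyloxy)-2-[4-(benzyloxy)phenyl]-8-{(2S,4S)-7-(benzyloxy)-2-[4-(benzyloxy)phenyl]chroman-4-yl}chromane
Product: 25 (2R,3R)-8-[(2S,4S)-7-hydroxy-2-(4-hydroxyphenyl)chroman-4-yl]-2-(4-hydroxyphenyl)chromane-3,5,7-triol
Conditions: H2 (1 atm), Pd(OH)2/C, THF/MeOH, rt
Reagents that add atoms: none
Why: Hydrogenolysis of the six benzyl ethers over Pd(OH)2/C; the benzylic C–O bonds of the two pyran rings and the diarylmethine C–C bond are cleaved far more slowly, so all four stereocentres should be kept.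

**Compound list**

1 | 1,3,5-trifluorobenzene | Fc1cc(F)cc(F)c1 | starting material
2 | 1,3-bis(benzyloxy)-5-fluorobenzene | Fc1cc(OCc2ccccc2)cc(OCc2ccccc2)c1 | intermediate
3 | [2,4-bis(benzyloxy)-6-fluorobenzylidene]dimethyliminium chloride | C[N+](C)=Cc1c(F)cc(OCc2ccccc2)cc1OCc1ccccc1.[Cl-] | intermediate (not isolated)
4 | 2,4-bis(benzyloxy)-6-fluorobenzaldehyde | O=Cc1c(F)cc(OCc2ccccc2)cc1OCc1ccccc1 | intermediate
5 | [2,4-bis(benzyloxy)-6-fluorophenyl]methanol | OCc1c(F)cc(OCc2ccccc2)cc1OCc1ccccc1 | intermediate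
6 | 1,5-bis(benzyloxy)-2-(bromomethyl)-3-fluorobenzene | BrCc1c(F)cc(OCc2ccccc2)cc1OCc1ccccc1 | intermediate
7 | 2-(trimethylsilyl)-1,3-dithiane | C[Si](C)(C)C1SCCCS1 | starting material
8 | 2-lithio-2-(trimethylsilyl)-1,3-dithiane | [Li]C1([Si](C)(C)C)SCCCS1 | intermediate (not isolated)
9 | 2-{[2,4-bis(benzyloxy)-6-fluorophenyl]methyl}-2-(trimethylsilyl)-1,3-dithiane | C[Si](C)(C)C1(Cc2c(F)cc(OCc3ccccc3)cc2OCc2ccccc2)SCCCS1 | intermediate
10 | 4-(benzyloxy)benzaldehyde | O=Cc1ccc(OCc2ccccc2)cc1 | starting material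
11 | caesium [4-(benzyloxy)phenyl](2-{[2,4-bis(benzyloxy)-6-fluorophenyl]methyl}-1,3-dithian-2-yl)methanolate (racemic) | [Cs+].[O-]C(c1ccc(OCc2ccccc2)cc1)C1(Cc2c(F)cc(OCc3ccccc3)cc2OCc2ccccc2)SCCCS1 | intermediate (not isolated)
12 | rac-5,7-bis(benzyloxy)-2-[4-(benzyloxy)phenyl]spiro[chromane-3,2'-[1,3]dithiane] | C1(c2ccc(OCc3ccccc3)cc2)Oc2cc(OCc3ccccc3)cc(OCc3ccccc3)c2CC12SCCCS2 | intermediate
13 | rac-5,7-bis(benzyloxy)-2-[4-(benzyloxy)phenyl]chroman-3-one | O=C1Cc2c(OCc3ccccc3)cc(OCc3ccccc3)cc2OC1c1ccc(OCc2ccccc2)cc1 | intermediate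
14 | (2R,3R)-5,7-bis(benzyloxy)-2-[4-(benzyloxy)phenyl]chroman-3-ol | C(c1ccccc1)Oc1cc(OCc2ccccc2)c2c(c1)O[C@H](c1ccc(OCc3ccccc3)cc1)[C@H](O)C2 | intermediate
15 | (2R,3R)-3,5,7-tris(benzyloxy)-2-[4-(benzyloxy)phenyl]chromane | C(c1ccccc1)Oc1cc(OCc2ccccc2)c2c(c1)O[C@H](c1ccc(OCc3ccccc3)cc1)[C@H](OCc1ccccc1)C2 | intermediate
16 | (2R,3R)-3,5,7-tris(benzyloxy)-2-[4-(benzyloxy)phenyl]-8-bromochromane | C(c1ccccc1)Oc1cc(OCc2ccccc2)c2c(c1Br)O[C@H](c1ccc(OCc3ccccc3)cc1)[C@H](OCc1ccccc1)C2 | intermediate
17 | 7-hydroxy-4H-chromen-4-one | O=c1ccoc2cc(O)ccc12 | starting material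
18 | 7-(benzyloxy)-4H-chromen-4-one | O=c1ccoc2cc(OCc3ccccc3)ccc12 | intermediate
19 | [4-(benzyloxy)phenyl]boronic acid | OB(O)c1ccc(OCc2ccccc2)cc1 | starting material
20 | (2S)-7-(benzyloxy)-2-[4-(benzyloxy)phenyl]chroman-4-one | C(c1ccccc1)Oc1ccc([C@@H]2CC(=O)c3ccc(OCc4ccccc4)cc3O2)cc1 | intermediate
21 | (2R,3R)-3,5,7-tris(benzyloxy)-2-[4-(benzyloxy)phenyl]-8-lithiochromane | C(c1ccccc1)Oc1cc(OCc2ccccc2)c2c(c1[Li])O[C@H](c1ccc(OCc3ccccc3)cc1)[C@H](OCc1ccccc1)C2 | intermediate (not isolated)
22 | (2S)-7-(benzyloxy)-2-[4-(benzyloxy)phenyl]-4-[(2R,3R)-3,5,7-tris(benzyloxy)-2-[4-(benzyloxy)phenyl]chroman-8-yl]chroman-4-ol (both C4 epimers) | C(c1ccccc1)Oc1ccc([C@@H]2CC(O)(c3c(OCc4ccccc4)cc(OCc4ccccc4)c4c3O[C@H](c3ccc(OCc5ccccc5)cc3)[C@H](OCc3ccccc3)C4)c3ccc(OCc4ccccc4)cc3O2)cc1 | intermediate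
23 | C4 benzylic cation of 22 (trifluoroacetate) | C(c1ccccc1)Oc1ccc([C@@H]2C[C+](c3c(OCc4ccccc4)cc(OCc4ccccc4)c4c3O[C@H](c3ccc(OCc5ccccc5)cc3)[C@H](OCc3ccccc3)C4)c3ccc(OCc4ccccc4)cc3O2)cc1.[O-]C(=O)C(F)(F)F | intermediate (not isolated)
24 | (2R,3R)-3,5,7-tris(benzyloxy)-2-[4-(benzyloxy)phenyl]-8-{(2S,4S)-7-(benzyloxy)-2-[4-(benzyloxy)phenyl]chroman-4-yl}chromane | C(c1ccccc1)Oc1ccc([C@@H]2C[C@H](c3c(OCc4ccccc4)cc(OCc4ccccc4)c4c3O[C@H](c3ccc(OCc5ccccc5)cc3)[C@H](OCc3ccccc3)C4)c3ccc(OCc4ccccc4)cc3O2)cc1 | intermediate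
25 | (2R,3R)-8-[(2S,4S)-7-hydroxy-2-(4-hydroxyphenyl)chroman-4-yl]-2-(4-hydroxyphenyl)chromane-3,5,7-triol | Oc1ccc([C@@H]2C[C@H](c3c(O)cc(O)c4c3O[C@H](c3ccc(O)cc3)[C@H](O)C4)c3ccc(O)cc3O2)cc1 | target

**Step count and risks**

Total steps: 15. Longest linear sequence: 13 (steps 1–10, then 13–15).

Steps most likely to fail:

1. Step 6. The silyl dithiane may be protodesilylated by adventitious proton sources before it adds. The sequence may also stall at the open-chain alkoxide, because displacement of a fluoride that is only inductively activated is slow; hydride transfer from that alkoxide to the aldehyde would then drain material. Fallback (sets out from 10, rejoins the route at 13): Claisen–Schmidt condensation of 10 with purchased 1-[2,4-bis(benzyloxy)-6-hydroxyphenyl]ethanone (KOH, EtOH) should give (E)-1-[2,4-bis(benzyloxy)-6-hydroxyphenyl]-3-[4-(benzyloxy)phenyl]prop-2-en-1-one F1. NaBH4 in THF/EtOH followed by dilute acid should reduce it to the allylic alcohol and cyclise it to rac-5,7-bis(benzyloxy)-2-[4-(benzyloxy)phenyl]-2H-chromene F2. Hydroboration–oxidation (BH3·THF, then NaOH/H2O2) should give the racemic 2,3-trans-5,7-bis(benzyloxy)-2-[4-(benzyloxy)phenyl]chroman-3-ol F3, and Dess–Martin oxidation should give ketone 13. Ring C is closed here through O1–C2 by classical flavonoid chemistry, and the stereochemistry is again left to step 8.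

2. Step 8. Epimerisation at C2 may be too slow relative to hydride transfer, so that the reaction becomes a simple kinetic resolution, or the catalyst may discriminate poorly between the faces of a ketone flanked by two sp3 carbons. Fallback (sets out from 13, rejoins at 14): reduction with LiBH(s-Bu)3 in THF at −78 °C, with hydride entering anti to the C2 aryl group, should give the racemic 2,3-cis-5,7-bis(benzyloxy)-2-[4-(benzyloxy)phenyl]chroman-3-ol F4. Esterification with (S)-2-methoxy-2-phenylacetic acid (DCC, DMAP) should give the diastereomeric esters (2R,3R)-5,7-bis(benzyloxy)-2-[4-(benzyloxy)phenyl]chroman-3-yl (S)-2-methoxy-2-phenylacetate F5 and its (2S,3S) diastereomer F6, to be separated by chromatography or crystallisation. Hydrolysis of F5 with LiOH in THF/MeOH/H2O should give 14.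

3. Step 13. The hindered aryllithium may enolise the flavanone in place of adding to it, with ring-opening to the chalcone, loss of material and erosion of the C2 configuration of recovered ketone. Fallback (sets out from 16 and 20, rejoins at 25): bromine–lithium exchange on 16 and quenching with 2-isopropoxy-4,4,5,5-tetramethyl-1,3,2-dioxaborolane should give the 8-(4,4,5,5-tetramethyl-1,3,2-dioxaborolan-2-yl) derivative of 15 F7. Ketone 20 with KN(SiMe3)2 and PhNTf2 in THF at −78 °C should give (2S)-7-(benzyloxy)-2-[4-(benzyloxy)phenyl]-2H-chromen-4-yl trifluoromethanesulfonate F8. Suzuki–Miyaura coupling (Pd(OAc)2, SPhos, K3PO4, toluene/H2O, 80 °C) should give the 4-aryl-2H-chromene F9. Hydrogen over Pd(OH)2/C should then add to C3=C4 from the face opposite the C2 aryl group (2,4-cis) and remove all benzyl groups, giving 25 directly.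

**Further compounds**

F1 | step 6 | (E)-1-[2,4-bis(benzyloxy)-6-hydroxyphenyl]-3-[4-(benzyloxy)phenyl]prop-2-en-1-one | O=C(/C=C/c1ccc(OCc2ccccc2)cc1)c1c(O)cc(OCc2ccccc2)cc1OCc1ccccc1
F2 | step 6 | rac-5,7-bis(benzyloxy)-2-[4-(benzyloxy)phenyl]-2H-chromene | C1(c2ccc(OCc3ccccc3)cc2)C=Cc2c(OCc3ccccc3)cc(OCc3ccccc3)cc2O1
F3 | step 6 | rac-(2R,3S)-5,7-bis(benzyloxy)-2-[4-(benzyloxy)phenyl]chroman-3-ol (2,3-trans, both enantiomers) | O[C@H]1Cc2c(OCc3ccccc3)cc(OCc3ccccc3)cc2O[C@@H]1c1ccc(OCc2ccccc2)cc1.O[C@@H]1Cc2c(OCc3ccccc3)cc(OCc3ccccc3)cc2O[C@H]1c1ccc(OCc2ccccc2)cc1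
F4 | step 8 | rac-(2R,3R)-5,7-bis(benzyloxy)-2-[4-(benzyloxy)phenyl]chroman-3-ol (2,3-cis, both enantiomers) | C(c1ccccc1)Oc1cc(OCc2ccccc2)c2c(c1)O[C@H](c1ccc(OCc3ccccc3)cc1)[C@H](O)C2.C(c1ccccc1)Oc1cc(OCc2ccccc2)c2c(c1)O[C@@H](c1ccc(OCc3ccccc3)cc1)[C@@H](O)C2
F5 | step 8 | (2R,3R)-5,7-bis(benzyloxy)-2-[4-(benzyloxy)phenyl]chroman-3-yl (S)-2-methoxy-2-phenylacetate | C(c1ccccc1)Oc1cc(OCc2ccccc2)c2c(c1)O[C@H](c1ccc(OCc3ccccc3)cc1)[C@H](OC(=O)[C@@H](OC)c1ccccc1)C2
F6 | step 8 | (2S,3S)-5,7-bis(benzyloxy)-2-[4-(benzyloxy)phenyl]chroman-3-yl (S)-2-methoxy-2-phenylacetate | C(c1ccccc1)Oc1cc(OCc2ccccc2)c2c(c1)O[C@@H](c1ccc(OCc3ccccc3)cc1)[C@@H](OC(=O)[C@@H](OC)c1ccccc1)C2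
F7 | step 13 | (2R,3R)-3,5,7-tris(benzyloxy)-2-[4-(benzyloxy)phenyl]-8-(4,4,5,5-tetramethyl-1,3,2-dioxaborolan-2-yl)chromane | C(c1ccccc1)Oc1cc(OCc2ccccc2)c2c(c1B1OC(C)(C)C(C)(C)O1)O[C@H](c1ccc(OCc3ccccc3)cc1)[C@H](OCc1ccccc1)C2
F8 | step 13 | (2S)-7-(benzyloxy)-2-[4-(benzyloxy)phenyl]-2H-chromen-4-yl trifluoromethanesulfonate | C(c1ccccc1)Oc1ccc([C@@H]2C=C(OS(=O)(=O)C(F)(F)F)c3ccc(OCc4ccccc4)cc3O2)cc1
F9 | step 13 | (2S)-7-(benzyloxy)-2-[4-(benzyloxy)phenyl]-4-[(2R,3R)-3,5,7-tris(benzyloxy)-2-[4-(benzyloxy)phenyl]chroman-8-yl]-2H-chromene | C(c1ccccc1)Oc1ccc([C@@H]2C=C(c3c(OCc4ccccc4)cc(OCc4ccccc4)c4c3O[C@H](c3ccc(OCc5ccccc5)cc3)[C@H](OCc3ccccc3)C4)c3ccc(OCc4ccccc4)cc3O2)cc1
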